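**Plan**
- Retrosynthesis: the succinate ester and the two phenol benzyl ethers are cut last. The δ-lactone is then cut at C4–C3 and C1–C8a together, giving a 2-bromo-3,6-bis(benzyloxy)benzyl bromide and an (S)-5-silyloxyhexyl N,N-diisopropylcarbamate.
- Enabling feature: the C3–O2–C1(=O) array of the lactone is a carbamate in disguise. C3 can be a configurationally stable α-oxy carbanion and C1 an acyl acceptor, while C4 (benzylic bromide) and C8a (aryl bromide next to C8–O) on the hydroquinone ring pair an electrophile with a latent nucleophile, so a one-pot anionic [3+3] annulation is possible.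
- Forward: the side chain is built from (S)-propylene oxide and allyl Grignard (4 steps), the arene from bromohydroquinone (4 steps). The annulation closes the only ring that has to be made, and the C8a bromine and the diisopropylamino group leave in that same step. Desilylation, succinylation and hydrogenolysis finish the route.
- Stereochemistry: C4' (S) comes from (S)-propylene oxide. C3 (R) comes from (−)-sparteine-mediated removal of the pro-S proton and retentive benzylation, independent of C4'.

Key step: step 9

Remark: the sparteine-complexed α-lithio carbamate is assumed to react with the benzylic bromide with retention, as is general for non-benzylic α-oxygenated organolithiums.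

Step 1
Reactants: 1 (S)-2-methyloxirane [(S)-propylene oxide]; 2 allylmagnesium bromide
Product: 3 (S)-hex-5-en-2-ol
Conditions: CuI (10 mol%), THF, −30 → 0 °C; aq NH4Cl
Reagents that add atoms: allylmagnesium bromide (2), C=CC[Mg]Br
Why: Copper-catalysed Grignard opening of a terminal epoxide takes place at the unsubstituted carbon, so the C–O stereocentre of 1 is carried unchanged into 3 as (S).

Step 2
Reactants: 3 (S)-hex-5-en-2-ol; 4 tert-butyl(chloro)diphenylsilane
Product: 5 (S)-tert-butyl(hex-5-en-2-yloxy)diphenylsilane
Conditions: imidazole, DMF, rt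
Reagents that add atoms: tert-butyl(chloro)diphenylsilane (4), CC(C)(C)[Si](Cl)(c1ccccc1)c1ccccc1
Why: Standard silylation of a secondary alcohol; the TBDPS ether coordinates lithium poorly, tolerates the later acid stage and is orthogonal to the benzyl ethers.

Step 3
Reactants: 5 (S)-tert-butyl(hex-5-en-2-yloxy)diphenylsilane; 6 hydrogen peroxide
Product: 7 (S)-5-[(tert-butyldiphenylsilyl)oxy]hexan-1-ol
Conditions: 9-BBN, THF, 0 °C → rt; then 3 M NaOH, 30% H2O2, 0 °C → rt
Reagents that add atoms: hydrogen peroxide (6), OO
Why: Anti-Markovnikov hydroboration of the terminal alkene with 9-BBN followed by oxidative work-up should give only the primary alcohol.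

Step 4
Reactants: 7 (S)-5-[(tert-butyldiphenylsilyl)oxy]hexan-1-ol; 8 N,N-diisopropylcarbamoyl chloride
Product: 9 (S)-5-[(tert-butyldiphenylsilyl)oxy]hexyl N,N-diisopropylcarbamate
Conditions: Et3N, CH2Cl2, reflux
Reagents that add atoms: N,N-diisopropylcarbamoyl chloride (8), CC(C)N(C(C)C)C(=O)Cl
Why: O-Carbamoylation of the primary alcohol installs the hindered carbamate that directs and stabilises α-lithiation and later supplies C1.

Step 5
Reactants: 10 2-bromobenzene-1,4-diol (bromohydroquinone); 11 benzyl bromide
Product: 12 1,4-bis(benzyloxy)-2-bromobenzene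
Conditions: K2CO3, DMF, 60 °C
Reagents that add atoms: benzyl bromide (11), BrCc1ccccc1
Why: Williamson etherification of both phenols.

Step 6
Reactants: 12 1,4-bis(benzyloxy)-2-bromobenzene; 13 N,N-dimethylformamide
Product: 14 3,6-bis(benzyloxy)-2-bromobenzaldehyde
Conditions: LDA, THF, −78 °C; DMF, −78 → 0 °C; aq NH4Cl
Reagents that add atoms: N,N-dimethylformamide (13), CN(C)C=O
Why: Directed ortho-metalation: LDA should remove the most acidic ring proton, the one flanked by bromine and a benzyloxy group, at a temperature where the ortho-bromoaryllithium keeps its bromine, and DMF formylates it.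

Step 7
Reactants: 14 3,6-bis(benzyloxy)-2-bromobenzaldehyde
Product: 15 [3,6-bis(benzyloxy)-2-bromophenyl]methanol
Conditions: NaBH4, THF/MeOH, 0 °C
Reagents that add atoms: none
Why: Borohydride reduction of the aldehyde; the aryl bromide and benzyl ethers are inert.

Step 8
Reactants: 15 [3,6-bis(benzyloxy)-2-bromophenyl]methanol; 16 phosphorus tribromide
Product: 17 1,4-bis(benzyloxy)-2-bromo-3-(bromomethyl)benzene
Conditions: PBr3, CH2Cl2, 0 °C
Reagents that add atoms: phosphorus tribromide (16), BrP(Br)Br
Why: Conversion of a primary benzylic alcohol into the bromide by SN2 displacement of its phosphite ester.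

Step 9
Reactants: 9 (S)-5-[(tert-butyldiphenylsilyl)oxy]hexyl N,N-diisopropylcarbamate; 17 1,4-bis(benzyloxy)-2-bromo-3-(bromomethyl)benzene
Product: 21 (R)-5,8-bis(benzyloxy)-3-{(S)-4-[(tert-butyldiphenylsilyl)oxy]pentyl}isochroman-1-one, via lithiated carbamate 18 (not isolated), via benzylated bromoaryl carbamate 19 (not isolated), via hydroxy amide 20 (not isolated)
Conditions: 9 (1.3 equiv), s-BuLi, (−)-sparteine, Et2O, −78 °C, 5 h; 17, −78 °C; t-BuLi (2.2 equiv), −78 → 0 °C; aq NH4Cl; crude, CSA (1.5 equiv), PhMe, 80 °C
Reagents that add atoms: none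
Why: s-BuLi/(−)-sparteine removes the pro-S proton α to oxygen of 9 to give the configurationally stable, carbonyl-chelated organolithium 18, which is benzylated by 17 with retention to form C4–C3 and set C3 as (R) in 19; t-BuLi then effects Br–Li exchange at C8a and the aryllithium attacks the carbamate carbonyl to form C1–C8a. The closest known reaction types are the Hoppe asymmetric lithiation–substitution of O-alkyl N,N-diisopropylcarbamates and the Parham cyclisation (anionic Fries-type O→C carbamoyl transfer) of aryllithiums onto carbamates. The six-membered ring closes by 6-exo-trig attack of C8a–Li on C1=O; the tetrahedral adduct opens to the alkoxide of amide 20, and acid re-closes the same ring by 6-exo-trig attack of the C3 hydroxyl on the amide carbonyl with loss of diisopropylamine, an acyl–oxygen process that leaves C3 untouched. C3 is controlled by the sparteine-complexed base alone and does not depend on the remote C4' centre. The step needs SN2 attack of 18 at the benzylic bromide in preference to Br–Li exchange at the aryl bromide, which the much higher SN2 reactivity of the primary benzylic bromide toward the chelated carbanion at −78 °C in Et2O should secure, and it needs exchange at C–Br in preference to deprotonation by t-BuLi, which the rate of Br–Li exchange at −78 °C should secure.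

Step 10
Reactants: 21 (R)-5,8-bis(benzyloxy)-3-{(S)-4-[(tert-butyldiphenylsilyl)oxy]pentyl}isochroman-1-one
Product: 22 (R)-5,8-bis(benzyloxy)-3-[(S)-4-hydroxypentyl]isochroman-1-one
Conditions: TBAF, AcOH, THF, rt
Reagents that add atoms: none
Why: Fluoride-induced cleavage of the silyl ether, buffered with acetic acid so that the lactone is neither opened nor eliminated across C3–C4.

Step 11
Reactants: 22 (R)-5,8-bis(benzyloxy)-3-[(S)-4-hydroxypentyl]isochroman-1-one; 23 succinic anhydride
Product: 24 4-({(S)-5-[(R)-5,8-bis(benzyloxy)-1-oxoisochroman-3-yl]pentan-2-yl}oxy)-4-oxobutanoic acid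
Conditions: DMAP, Et3N, CH2Cl2, rt; 1 M HCl wash
Reagents that add atoms: succinic anhydride (23), O=C1CCC(=O)O1
Why: DMAP-catalysed ring-opening of the anhydride by the secondary alcohol gives the half-ester with retention at C4'; both phenols are still masked, so acylation is confined to the side chain.

Step 12
Reactants: 24 4-({(S)-5-[(R)-5,8-bis(benzyloxy)-1-oxoisochroman-3-yl]pentan-2-yl}oxy)-4-oxobutanoic acid
Product: 25 Aspergimarin B
Conditions: H2 (1 atm), 10% Pd/C, EtOAc, rt
Reagents that add atoms: none
Why: Hydrogenolysis of the two aryl benzyl ethers should leave the lactone, the alkyl ester and the acid untouched, since the C3–O bond is not benzylic.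

**Compound list**
1 | (S)-2-methyloxirane | C[C@H]1CO1 | starting material
2 | allylmagnesium bromide | C=CC[Mg]Br | starting material
3 | (S)-hex-5-en-2-ol | C[C@H](O)CCC=C | intermediate
4 | tert-butyl(chloro)diphenylsilane | CC(C)(C)[Si](Cl)(c1ccccc1)c1ccccc1 | starting material
5 | (S)-tert-butyl(hex-5-en-2-yloxy)diphenylsilane | C[C@H](O[Si](c1ccccc1)(c1ccccc1)C(C)(C)C)CCC=C | intermediate
6 | hydrogen peroxide | OO | starting material
7 | (S)-5-[(tert-butyldiphenylsilyl)oxy]hexan-1-ol | C[C@H](O[Si](c1ccccc1)(c1ccccc1)C(C)(C)C)CCCCO | intermediate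
8 | N,N-diisopropylcarbamoyl chloride | CC(C)N(C(C)C)C(=O)Cl | starting material
9 | (S)-5-[(tert-butyldiphenylsilyl)oxy]hexyl N,N-diisopropylcarbamate | C[C@H](O[Si](c1ccccc1)(c1ccccc1)C(C)(C)C)CCCCOC(=O)N(C(C)C)C(C)C | intermediate
10 | 2-bromobenzene-1,4-diol | Oc1ccc(O)c(Br)c1 | starting material
11 | benzyl bromide | BrCc1ccccc1 | starting material
12 | 1,4-bis(benzyloxy)-2-bromobenzene | Brc1cc(OCc2ccccc2)ccc1OCc1ccccc1 | intermediate
13 | N,N-dimethylformamide | CN(C)C=O | starting material
14 | 3,6-bis(benzyloxy)-2-bromobenzaldehyde | O=Cc1c(Br)c(OCc2ccccc2)ccc1OCc1ccccc1 | intermediate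
15 | [3,6-bis(benzyloxy)-2-bromophenyl]methanol | OCc1c(Br)c(OCc2ccccc2)ccc1OCc1ccccc1 | intermediate
16 | phosphorus tribromide | BrP(Br)Br | starting material
17 | 1,4-bis(benzyloxy)-2-bromo-3-(bromomethyl)benzene | BrCc1c(Br)c(OCc2ccccc2)ccc1OCc1ccccc1 | intermediate
18 | (1S,5S)-5-[(tert-butyldiphenylsilyl)oxy]-1-lithiohexyl N,N-diisopropylcarbamate, as its (−)-sparteine complex (formed in the flask) | C[C@H](O[Si](c1ccccc1)(c1ccccc1)C(C)(C)C)CCC[C@H]([Li])OC(=O)N(C(C)C)C(C)C | intermediate
19 | (2R,6S)-1-[3,6-bis(benzyloxy)-2-bromophenyl]-6-[(tert-butyldiphenylsilyl)oxy]heptan-2-yl N,N-diisopropylcarbamate (formed in the flask) | C[C@H](O[Si](c1ccccc1)(c1ccccc1)C(C)(C)C)CCC[C@H](Cc1c(Br)c(OCc2ccccc2)ccc1OCc1ccccc1)OC(=O)N(C(C)C)C(C)C | intermediate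
20 | 3,6-bis(benzyloxy)-2-{(2R,6S)-6-[(tert-butyldiphenylsilyl)oxy]-2-hydroxyheptyl}-N,N-diisopropylbenzamide (crude, not isolated) | C[C@H](O[Si](c1ccccc1)(c1ccccc1)C(C)(C)C)CCC[C@H](Cc1c(C(=O)N(C(C)C)C(C)C)c(OCc2ccccc2)ccc1OCc1ccccc1)O | intermediate
21 | (R)-5,8-bis(benzyloxy)-3-{(S)-4-[(tert-butyldiphenylsilyl)oxy]pentyl}isochroman-1-one | C[C@H](O[Si](c1ccccc1)(c1ccccc1)C(C)(C)C)CCC[C@@H]1Cc2c(OCc3ccccc3)ccc(OCc3ccccc3)c2C(=O)O1 | intermediate
22 | (R)-5,8-bis(benzyloxy)-3-[(S)-4-hydroxypentyl]isochroman-1-one | C[C@H](O)CCC[C@@H]1Cc2c(OCc3ccccc3)ccc(OCc3ccccc3)c2C(=O)O1 | intermediate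
23 | succinic anhydride | O=C1CCC(=O)O1 | starting material
24 | 4-({(S)-5-[(R)-5,8-bis(benzyloxy)-1-oxoisochroman-3-yl]pentan-2-yl}oxy)-4-oxobutanoic acid | C[C@@H](CCC[C@@H]1Cc2c(OCc3ccccc3)ccc(OCc3ccccc3)c2C(=O)O1)OC(=O)CCC(=O)O | intermediate
25 | Aspergimarin B | C[C@@H](CCC[C@@H]1Cc2c(O)ccc(O)c2C(=O)O1)OC(=O)CCC(=O)O | target

**Totals**
Total step count: 12. Longest linear sequence: 8 steps (steps 1–4 and 9–12; the arene branch, steps 5–8 and 9–12, is equally long).

**Steps most likely to fail**

Step 9. Electron transfer or Br–Li exchange between the lithiated carbamate and the dibromide could erode yield and enantiopurity, and the doubly ortho-substituted diisopropylamide could lactonise sluggishly under acid. The fallback sets out from 17 and from 9 (lithiated to 18 as in the route) and comes back at 21. Bromide 17 would be converted by copper-catalysed borylation (B2pin2, CuI, PPh3, LiOMe, DMF) into 2-[3,6-bis(benzyloxy)-2-bromobenzyl]-4,4,5,5-tetramethyl-1,3,2-dioxaborolane F1. Organolithium 18 would be trapped with F1 at −78 °C and the boronate complex warmed so that the benzyl group migrates from boron to carbon with expulsion of the carbamate (lithiation–borylation, inversion at C3), giving the secondary boronic ester (R)-configured at C3, F2. Oxidation with NaOH/H2O2 with retention would give (2R,6S)-1-[3,6-bis(benzyloxy)-2-bromophenyl]-6-[(tert-butyldiphenylsilyl)oxy]heptan-2-ol F3. Palladium-catalysed intramolecular alkoxycarbonylation (Pd(OAc)2, Xantphos, CO, Et3N, PhMe, 100 °C) would then close the lactone to 21, so no hindered amide has to be lactonised.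

Step 6. The base could attack the benzylic O–CH2 positions (Wittig-type rearrangement), or the ortho-bromoaryllithium could lose lithium bromide or let bromine migrate. The fallback sets out from 10 and comes back at 14, interchanging the protecting groups after the formylation. Compound 10 would be methylated (MeI, K2CO3) to 2-bromo-1,4-dimethoxybenzene F4, a substrate without benzylic protons. The same lithiation–formylation would give 2-bromo-3,6-dimethoxybenzaldehyde F5. BBr3 would cleave both methyl ethers to 2-bromo-3,6-dihydroxybenzaldehyde F6, and benzylation with 11 and K2CO3 would give 14.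

Step 12. Hydrogenolysis of the hindered C8 benzyl ether next to the lactone carbonyl could stall, and the electron-rich hydroquinone could oxidise in air during filtration of the catalyst. The fallback sets out from 24 and ends at 25 without new intermediates: Lewis-acid debenzylation with BCl3 and pentamethylbenzene as cation scavenger in CH2Cl2 at −78 °C, a non-reductive cleavage that the ester, lactone and acid should tolerate.

**Further compounds**
F1 | step 9 | 2-[3,6-bis(benzyloxy)-2-bromobenzyl]-4,4,5,5-tetramethyl-1,3,2-dioxaborolane | CC1(C)OB(Cc2c(Br)c(OCc3ccccc3)ccc2OCc2ccccc2)OC1(C)C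
F2 | step 9 | 2-{(2R,6S)-1-[3,6-bis(benzyloxy)-2-bromophenyl]-6-[(tert-butyldiphenylsilyl)oxy]heptan-2-yl}-4,4,5,5-tetramethyl-1,3,2-dioxaborolane | C[C@H](O[Si](c1ccccc1)(c1ccccc1)C(C)(C)C)CCC[C@@H](B1OC(C)(C)C(C)(C)O1)Cc1c(Br)c(OCc2ccccc2)ccc1OCc1ccccc1
F3 | step 9 | (2R,6S)-1-[3,6-bis(benzyloxy)-2-bromophenyl]-6-[(tert-butyldiphenylsilyl)oxy]heptan-2-ol | C[C@H](O[Si](c1ccccc1)(c1ccccc1)C(C)(C)C)CCC[C@@H](O)Cc1c(Br)c(OCc2ccccc2)ccc1OCc1ccccc1
F4 | step 6 | 2-bromo-1,4-dimethoxybenzene | COc1ccc(OC)c(Br)c1
F5 | step 6 | 2-bromo-3,6-dimethoxybenzaldehyde | COc1ccc(OC)c(C=O)c1Br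
F6 | step 6 | 2-bromo-3,6-dihydroxybenzaldehyde | O=Cc1c(O)ccc(O)c1Br
F0 | step 12 | none | none
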